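5 questions stand here, and they all ask how much target 4 flasks hold at the end.

the same everywhere: starting material 0.20 M; catalyst 24 mM
- birch: partner 0.18 M; second substrate 0.20 M; temperature 60 °C; run made earlier
- oak: partner 0.72 M; second substrate 0.20 M; temperature 82 °C; run made earlier
- cedar: partner 0.36 M; second substrate 0.40 M; temperature 60 °C; run made earlier
- grey: partner 0.360 M; second substrate 0.200 M; temperature 70 °C; time 10 min
- teal: partner 0.360 M; second substrate 0.200 M; temperature 50 °C; time 10 min
- red: partner 0.360 M; second substrate 0.200 M; at 50 °C until 5.0 min, from then on at 90 °C; time 10 min
- amber: partner 0.360 M; second substrate 0.200 M; temperature 90 °C; time 10 min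

| run | time / min | target / % | starting material / % |
|---|---|---|---|
| birch | 2.50 | 17.4 | 74.6 |
| birch | 5.00 | 9.7 | 75.4 |
| birch | 8.00 | 5.2 | 76.2 |
| birch | 10.0 | 3.9 | 76.3 |
| birch | 12.0 | 2.9 | 76.5 |
| birch | 15.0 | 2.0 | 76.2 |
| birch | 20.0 | 0.9 | 75.4 |
| oak | 0.833 | 48.6 | 35.5 |
| oak | 1.50 | 43.1 | 30.3 |
| oak | 3.00 | 33.4 | 23.8 |
| oak | 4.00 | 29.4 | 20.6 |
| oak | 6.00 | 23.7 | 16.5 |
| cedar | 1.50 | 29.3 | 64.3 |
| cedar | 3.00 | 18.2 | 70.3 |
| cedar | 5.00 | 10.4 | 73.5 |
| cedar | 10.0 | 2.7 | 74.5 |
| cedar | 20.0 | 0.6 | 75.5 |

(readings scatter by 0.5 percentage points)

1. which flask leads in amount of target, in percent of the starting material charged ("all alike" within 1.5 percentage points) (grey / teal / red / amber / all alike)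
2. how much target is there at the end, in percent of the starting material charged: grey
3. how much target is there at the end, in percent of the starting material charged: teal
4. how much target is there at the end, in percent of the starting material charged: red
5. how much target is there at the end, in percent of the starting material charged: amber



In birch the partner charge is less than the second substrate charge, and in cedar too. In both runs target sinks towards nothing, to 0.9 % in birch at 20.0 min, so I read that second substrate takes partner away from target.

So I carry one number, 0.800 for the asked flasks: the partner margin, partner charged less second substrate charged, as a fraction of the starting material charged. It is the same in all 4, so they differ by temperature.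

Oak has a margin of 2.60. There target over starting material reads 1.37 at first and 1.44 at the last reading, while the sum of the two falls. I read that nearly constant ratio as a fast equilibrium. Taking second substrate as used, and free partner as margin less target, the first reading gives a ratio of 0.648 per unit of free partner.

Now I freeze free partner in amber at 0.400, half the margin, so its ratio is 0.259. In oak the inverse of target plus starting material climbs 0.251 min⁻¹. I scale that climb by target times starting material at the lower ratio, which gives 7.63 % of target. Amber is hotter than oak, so I expect a little less.

Cedar has lost 6.40 % from target plus starting material at 1.50 min, less than the 26.6 % of oak at that time. Those two runs differ in their charges as well as in temperature, so this is a weak guide, but I put teal first.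

The forecast names teal, with 10 % in grey, 17 % in teal, 13 % in red and 10 % in amber, which is more than my figure, and says “Amber stays alive”.

The flasks give teal as leader, with 13.6 % in grey, 31.3 % in teal, 7.41 % in red and 4.77 % in amber.

    starting material + partner + catalyst ⇌ catalyst + target (K = 7.80 M⁻¹, k = 2.30 M⁻² s⁻¹, Ea = 35.0 kJ mol⁻¹, ΔH = −25.0 kJ mol⁻¹)
    second substrate + partner + catalyst → catalyst + second product (k = 2.00 M⁻² s⁻¹, Ea = 42.0 kJ mol⁻¹)
    starting material + target → side product (k = 0.00470 M⁻¹ s⁻¹, Ea = 66.0 kJ mol⁻¹)
    (constants at 50 °C)

Amber ends with free partner at 0.388 of the starting material charged, half its margin. Amber's target is low mainly through the return of target to starting material and partner: without that return amber holds 58.7 %, not 4.77 %.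

Side product holds one partner for two of starting material. So in a neighbour flask, amber with 0.50 M of starting material, the margin of 0.320 pays for a side product share of 64.0 %. The computed flask shows 64.7 % of side product, 0.201 % of target and 0.62 % of the partner charge left: partner is the limiting reagent there.

The earlier runs and the new flask were computed with constants of no real substance; the scatter is artificial.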